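**Plan**

- Retrosynthesis: remove the C3 acetate; cut C6–H and C7–H (ionic hydrogenation of a naphtho[2,3-b]furan); cut the furan C6–O bond (cyclodehydration) and the C7–naphthyl bond (ketone α-arylation); then cut C5–C6 and C9–C10 of ring B together. This leaves a ring A olefin (4), an arylacetyl chloride (9) and a bromonaphthalene (22).
- Enabling feature: in ring B, C10 is a benzylic quaternary carbon bonded to C9 (para to the C13 isopropyl group of ring C) and C6 carries oxygen. C6–C7–C8–C9 is therefore an arylacetyl unit (acylium carbon C6, nucleophilic arene carbon C9) and C5=C10 is the double bond of a ring A cyclohexene; a cationic [4+2] annulation (acylation–cycloalkylation) unites them.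
- Forward order: ring A (steps 1–3) and ring C (steps 4–6) are joined and ring B is closed in step 7; the naphthalene (steps 8–15) is attached at C7 (step 16); the furan ring closes (step 17) and is reduced to the cis-fused dihydrofuran (step 18); deacetylation ends the route (step 19).
- Stereochemistry: C3 from a CBS reduction (step 2); C10 by 1,4-induction from C3 and C5 by enolate protonation (step 7); C6 and C7 in step 18, where reversible protonation at C6 places the C6–O bond equatorial (α) and the cis ring fusion fixes the face of hydride delivery at C7.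

Key step: step 7

Remark: the lower half carries abietane numbers (C1 to C20; β is the face of the C20 methyl group), the naphthalene carries ordinary naphthalene locants, and the C7 epimers of 23 and 24 are treated as one compound because C7 becomes trigonal in 25.

**Route**

Step 1
Reactants: 1 4-methylcyclohex-2-en-1-one (racemic)
Product: 2 2,2,4-trimethylcyclohex-3-en-1-one
Conditions: KOtBu (2.3 equiv), MeI (2.5 equiv), t-BuOH/THF, 0 to 23 °C
Reagents that add atoms: iodomethane, CI
Why: Deconjugative α,α-dimethylation through the extended dienolate (the reaction that turns 4-en-3-one steroids into 4,4-dimethyl-5-en-3-ones) puts both methyl groups on C2 and leaves the double bond in the β,γ position, where the new quaternary carbon blocks reconjugation.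

Step 2
Reactants: 2 2,2,4-trimethylcyclohex-3-en-1-one
Product: 3 (1S)-2,2,4-trimethylcyclohex-3-en-1-ol
Conditions: (R)-2-methyl-CBS-oxazaborolidine (0.1 equiv), catecholborane, toluene, −78 to −40 °C
Reagents that add atoms: none
Why: Corey–Bakshi–Shibata reduction sets the carbinol stereocenter (future C3) because the catalyst tells the quaternary flank from the methylene flank as it does with tert-butyl methyl ketone, the (R)-catalyst giving the (S)-alcohol, and catecholborane at low temperature does not hydroborate the trisubstituted olefin.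

Step 3
Reactants: 3 (1S)-2,2,4-trimethylcyclohex-3-en-1-ol
Product: 4 (1S)-2,2,4-trimethylcyclohex-3-en-1-yl acetate
Conditions: Ac2O, pyridine, DMAP (cat.), CH2Cl2, 23 °C
Reagents that add atoms: acetic anhydride, CC(=O)OC(C)=O
Why: DMAP-catalysed acylation esterifies the hindered secondary alcohol with retention and gives an ester that should survive AlCl3, K3PO4, BBr3 at low temperature and CF3CO2H.

Step 4
Reactants: 5 1-methoxy-2-(propan-2-yl)benzene
Product: 6 1-[4-methoxy-3-(propan-2-yl)phenyl]ethan-1-one
Conditions: AcCl, AlCl3, CH2Cl2, 0 °C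
Reagents that add atoms: acetyl chloride, CC(=O)Cl
Why: Friedel–Crafts acylation goes para to the methoxy group, which is also the position least hindered by the isopropyl group.

Step 5
Reactants: 6 1-[4-methoxy-3-(propan-2-yl)phenyl]ethan-1-one
Product: 8 2-[4-methoxy-3-(propan-2-yl)phenyl]acetic acid, via thiomorpholide 7 (not isolated)
Conditions: S8, morpholine, 130 °C; then NaOH, H2O/EtOH, reflux; HCl
Reagents that add atoms: water, O (both carboxyl oxygens); sulfur, S1SSSSSSS1 (atoms only in 7); morpholine, C1COCCN1 (atoms only in 7)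
Why: The Willgerodt–Kindler reaction moves the oxidised carbon to the chain terminus to give the arylthioacetyl morpholide, and alkaline hydrolysis of this thioamide gives the arylacetic acid, as in the standard preparation of 4-methoxyphenylacetic acid.

Step 6
Reactants: 8 2-[4-methoxy-3-(propan-2-yl)phenyl]acetic acid
Product: 9 2-[4-methoxy-3-(propan-2-yl)phenyl]acetyl chloride
Conditions: (COCl)2, DMF (cat.), CH2Cl2, 0 to 23 °C
Reagents that add atoms: oxalyl chloride, ClC(=O)C(=O)Cl
Why: Acid chloride formation through the chloroiminium salt is clean for arylacetic acids and the crude chloride can be used after evaporation.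

Step 7
Reactants: 9 2-[4-methoxy-3-(propan-2-yl)phenyl]acetyl chloride; 4 (1S)-2,2,4-trimethylcyclohex-3-en-1-yl acetate
Product: 11 3β-acetoxy-12-methoxyabieta-8,11,13-trien-6-one (5α-H and 10β-methyl), via enone 10 (not isolated)
Conditions: 9 and AlCl3 (2.5 equiv), CH2Cl2, −78 °C; 4 added slowly; −78 to 0 °C; cold 1 M HCl
Reagents that add atoms: none
Why: AlCl3 ionises 9 to the acylium ion, which adds to C5 of the trisubstituted olefin of 4 (Markovnikov; the linear acylium ion tolerates the neopentyl position) and gives the tertiary C10 cation; this cation either closes directly or first loses H5 to the AlCl3-bound enone 10, whose β-carbon C10 is attacked by the arene in the same way, so that both branches converge on bond formation between C9 and C10 and on the aluminium enolate of 11. The closest known reaction type is the Friedel–Crafts acylation–cycloalkylation of arylacetyl chlorides with olefins that gives 2-tetralones (4-methoxyphenylacetyl chloride with ethene or isobutene, where the ring also closes meta to the methoxy group). Ring B is the only ring closed, by electrophilic aromatic substitution at C9 in a 6-endo mode with respect to the arene bond C8=C9, which creates the benzylic quaternary carbon. C10 is controlled by 1,4-induction from C3: in the chair-like transition state that keeps the C3 acetoxy group equatorial the arene enters C10 anti to the axial methyl group on C4, so that C9 ends trans and C20 cis to the acetate as in 3β-oxygenated trans-abietanes; C5 is controlled by protonation of the enolate from the α face, away from the two syn-axial β-methyl groups on C4 and C10, which gives the trans ring fusion. The step needs Markovnikov acylation (secured by the tertiary cation at C10), closure at C9 and not at C14 (secured by the isopropyl group that flanks C14 and activates C9 from the para position) and facial control at C10 (secured by the equatorial preference of the acetate; the product of attack on the other face is a diastereomer that chromatography removes, not the enantiomer).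

Step 8
Reactants: 12 6-methoxy-3,4-dihydronaphthalen-1(2H)-one
Product: 13 6-methoxy-2-methyl-3,4-dihydronaphthalen-1(2H)-one (racemic)
Conditions: LiN(iPr)2, THF, −78 °C; MeI, −78 to 0 °C
Reagents that add atoms: iodomethane, CI
Why: Kinetic enolate alkylation can only occur at C2, the single α-carbon that bears hydrogen, and low temperature favours mono-methylation.

Step 9
Reactants: 13 6-methoxy-2-methyl-3,4-dihydronaphthalen-1(2H)-one
Product: 14 6-methoxy-2-methyl-3,4-dihydronaphthalen-1-yl trifluoromethanesulfonate
Conditions: KN(SiMe3)2, PhNTf2, THF, −78 to 0 °C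
Reagents that add atoms: N-phenylbis(trifluoromethanesulfonimide), O=S(=O)(N(c1ccccc1)S(=O)(=O)C(F)(F)F)C(F)(F)F
Why: Enol triflate formation is unambiguous because 13 gives one enolate only, which is sulfonylated on oxygen.

Step 10
Reactants: 14 6-methoxy-2-methyl-3,4-dihydronaphthalen-1-yl trifluoromethanesulfonate
Product: 15 6-methoxy-2-methylnaphthalen-1-yl trifluoromethanesulfonate
Conditions: DDQ, 1,4-dioxane, 100 °C
Reagents that add atoms: none
Why: Dehydrogenation with DDQ proceeds by hydride abstraction at the allylic C3, helped by the para-methoxy group, and proton loss from C4, which turns the enol triflate into an aryl triflate.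

Step 11
Reactants: 15 6-methoxy-2-methylnaphthalen-1-yl trifluoromethanesulfonate; 16 4-methylpent-1-en-3-ol (racemic)
Product: 17 1-(6-methoxy-2-methylnaphthalen-1-yl)-4-methylpentan-3-one
Conditions: Pd(OAc)2 (5 mol %), LiCl, Bu4NCl, NaHCO3, DMF, 100 °C
Reagents that add atoms: none
Why: In this Heck reaction of a secondary allylic alcohol the aryl group adds to the terminal carbon and β-hydride elimination toward the carbinol carbon gives the enol and hence the saturated β-aryl ketone directly (the nabumetone-type process), with chloride keeping the triflate-derived catalyst on the neutral pathway that favours the linear product.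

Step 12
Reactants: 17 1-(6-methoxy-2-methylnaphthalen-1-yl)-4-methylpentan-3-one
Product: 18 1-(5-bromo-6-methoxy-2-methylnaphthalen-1-yl)-4-methylpentan-3-one
Conditions: NBS, MeCN, 0 °C, dark
Reagents that add atoms: N-bromosuccinimide, O=C1CCC(=O)N1Br
Why: Electrophilic aromatic bromination is directed by the methoxy group to the adjacent α-position C5 (the 1-position of a 2-methoxynaphthalene), which is far more reactive than the β-position C7 or the alkylated ring.

Step 13
Reactants: 18 1-(5-bromo-6-methoxy-2-methylnaphthalen-1-yl)-4-methylpentan-3-one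
Product: 19 1-[6-methoxy-2-methyl-5-(propan-2-yl)naphthalen-1-yl]-4-methylpentan-3-one
Conditions: iPrZnBr, Pd(OAc)2 (2 mol %), CPhos (4 mol %), THF/toluene, 23 °C
Reagents that add atoms: isopropylzinc bromide, CC(C)[Zn]Br
Why: Negishi coupling with the CPhos-ligated palladium catalyst joins secondary alkylzinc halides to ortho-substituted aryl bromides with reductive elimination faster than β-hydride elimination, so the isopropyl group should arrive unrearranged, and the ketone is inert to the organozinc.

Step 14
Reactants: 19 1-[6-methoxy-2-methyl-5-(propan-2-yl)naphthalen-1-yl]-4-methylpentan-3-one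
Product: 20 2-{2-[6-methoxy-2-methyl-5-(propan-2-yl)naphthalen-1-yl]ethyl}-2-(propan-2-yl)-1,3-dioxolane
Conditions: HOCH2CH2OH, TsOH·H2O (cat.), toluene, reflux, Dean–Stark trap
Reagents that add atoms: ethane-1,2-diol, OCCO
Why: Acid-catalysed ketalisation with azeotropic removal of water masks the side-chain ketone against the organolithium of step 15 and the base of step 16.

Step 15
Reactants: 20 2-{2-[6-methoxy-2-methyl-5-(propan-2-yl)naphthalen-1-yl]ethyl}-2-(propan-2-yl)-1,3-dioxolane
Product: 22 2-{2-[7-bromo-6-methoxy-2-methyl-5-(propan-2-yl)naphthalen-1-yl]ethyl}-2-(propan-2-yl)-1,3-dioxolane, via aryllithium 21 (not isolated)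
Conditions: n-BuLi, THF, 0 to 23 °C; then BrCl2CCCl2Br, −78 °C
Reagents that add atoms: 1,2-dibromo-1,1,2,2-tetrachloroethane, BrC(Cl)(Cl)C(Cl)(Cl)Br; n-butyllithium, [Li]CCCC (lithium only in 21)
Why: Directed ortho-metalation by the methoxy group can only reach C7, the one ortho position that still carries hydrogen (as in the 3-lithiation of 1-substituted 2-methoxynaphthalenes), THF without a diamine disfavours benzylic metalation, and the aryllithium takes up bromine from the polyhalide.

Step 16
Reactants: 11 3β-acetoxy-12-methoxyabieta-8,11,13-trien-6-one; 22 2-{2-[7-bromo-6-methoxy-2-methyl-5-(propan-2-yl)naphthalen-1-yl]ethyl}-2-(propan-2-yl)-1,3-dioxolane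
Product: 23 3β-acetoxy-12-methoxy-7α-{3-methoxy-7-methyl-4-(propan-2-yl)-8-[2-(2-(propan-2-yl)-1,3-dioxolan-2-yl)ethyl]naphthalen-2-yl}abieta-8,11,13-trien-6-one
Conditions: Pd2(dba)3 (2.5 mol %), XPhos (6 mol %), K3PO4, toluene, 90 °C
Reagents that add atoms: none
Why: In this palladium-catalysed ketone α-arylation K3PO4 enolises the 2-tetralone only toward the benzylic C7 (C5 is a hindered methine next to the quaternary C4), the zerovalent palladium inserts into the C–Br bond of 22, and the acidic doubly benzylic C7–H of the product lets the naphthyl group settle pseudoaxial (α), a configuration that step 17 erases in any case.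

Step 17
Reactants: 23 3β-acetoxy-12-methoxy-7α-{3-methoxy-7-methyl-4-(propan-2-yl)-8-[2-(2-(propan-2-yl)-1,3-dioxolan-2-yl)ethyl]naphthalen-2-yl}abieta-8,11,13-trien-6-one
Product: 25 3β-acetoxy-12-hydroxy-7-[7-methyl-8-(4-methyl-3-oxopentyl)-4-(propan-2-yl)naphthalen-2-yl]abieta-6,8,11,13-tetraene 6,3′-cyclic ether (aromatic naphtho[2,3-b]furan), via hydroxy ketone 24 (not isolated)
Conditions: BBr3, CH2Cl2, −78 to 0 °C; then 1 M HCl, THF, 40 °C
Reagents that add atoms: water, O (oxygen of the side-chain ketone)
Why: BBr3 cleaves both aryl methyl ethers faster than the secondary acetate, and the aqueous acid then hydrolyses the dioxolane and lets the freed naphthol of 24 add to the C6 ketone and lose water (the cyclodehydration of an α-(2-hydroxyaryl) ketone to a benzofuran), which is driven by the aromaticity of the new furan ring and leaves C3, C5 and C10 untouched.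

Step 18
Reactants: 25 3β-acetoxy-12-hydroxy-7-[7-methyl-8-(4-methyl-3-oxopentyl)-4-(propan-2-yl)naphthalen-2-yl]abieta-6,8,11,13-tetraene 6,3′-cyclic ether
Product: 26 3β-acetoxy-12-hydroxy-7α-[7-methyl-8-(4-methyl-3-oxopentyl)-4-(propan-2-yl)naphthalen-2-yl]abieta-8,11,13-triene 6α,3′-cyclic ether (cis-fused dihydrofuran with 6β-H and 7β-H)
Conditions: Et3SiH (5 equiv), CF3CO2H/CH2Cl2 (1:4), 0 °C
Reagents that add atoms: none
Why: In this ionic hydrogenation reversible protonation of the furan at C6 gives the C7 cation stabilised by the para-hydroxyphenyl ring C and the oxygenated naphthalene; because proton loss back to the furan should be faster than hydride capture, the C6 epimer that is reduced is the one with the C6–O bond equatorial (α, away from the syn-axial C19 and C20 methyl groups), Et3SiH can then reach C7 only from the β face that keeps the five-membered ring cis-fused, and the unactivated side-chain ketone is reduced far more slowly than this cation.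

Step 19
Reactants: 26 3β-acetoxy-12-hydroxy-7α-[7-methyl-8-(4-methyl-3-oxopentyl)-4-(propan-2-yl)naphthalen-2-yl]abieta-8,11,13-triene 6α,3′-cyclic ether
Product: 27 CNP0584944.1 (the 3β,12-diol)
Conditions: K2CO3 (cat.), MeOH, 23 °C
Reagents that add atoms: none
Why: Base-catalysed transesterification removes the secondary acetate without touching the ketone, the phenol or the dihydrofuran, and no stereocenter is involved.

**Compound list**

1 | 4-methylcyclohex-2-en-1-one (racemic) | CC1CCC(=O)C=C1 | starting material
2 | 2,2,4-trimethylcyclohex-3-en-1-one | CC1=CC(C)(C)C(=O)CC1 | intermediate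
3 | (1S)-2,2,4-trimethylcyclohex-3-en-1-ol | CC1=CC(C)(C)[C@@H](O)CC1 | intermediate
4 | (1S)-2,2,4-trimethylcyclohex-3-en-1-yl acetate | CC1=CC(C)(C)[C@@H](OC(C)=O)CC1 | intermediate
5 | 1-methoxy-2-(propan-2-yl)benzene | COc1ccccc1C(C)C | starting material
6 | 1-[4-methoxy-3-(propan-2-yl)phenyl]ethan-1-one | COc1ccc(C(C)=O)cc1C(C)C | intermediate
7 | 2-[4-methoxy-3-(propan-2-yl)phenyl]-1-(morpholin-4-yl)ethane-1-thione (not isolated) | COc1ccc(CC(=S)N2CCOCC2)cc1C(C)C | intermediate
8 | 2-[4-methoxy-3-(propan-2-yl)phenyl]acetic acid | COc1ccc(CC(=O)O)cc1C(C)C | intermediate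
9 | 2-[4-methoxy-3-(propan-2-yl)phenyl]acetyl chloride | COc1ccc(CC(=O)Cl)cc1C(C)C | intermediate
10 | (1S)-3-{[4-methoxy-3-(propan-2-yl)phenyl]acetyl}-2,2,4-trimethylcyclohex-3-en-1-yl acetate (not isolated) | CC1=C(C(=O)Cc2ccc(OC)c(C(C)C)c2)C(C)(C)[C@@H](OC(C)=O)CC1 | intermediate
11 | 3β-acetoxy-12-methoxyabieta-8,11,13-trien-6-one | C1c2cc(C(C)C)c(OC)cc2[C@@]2(C)CC[C@H](OC(C)=O)C(C)(C)[C@@H]2C1=O | intermediate
12 | 6-methoxy-3,4-dihydronaphthalen-1(2H)-one | COc1ccc2c(c1)CCCC2=O | starting material
13 | 6-methoxy-2-methyl-3,4-dihydronaphthalen-1(2H)-one (racemic) | COc1ccc2c(c1)CCC(C)C2=O | intermediate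
14 | 6-methoxy-2-methyl-3,4-dihydronaphthalen-1-yl trifluoromethanesulfonate | COc1ccc2c(c1)CCC(C)=C2OS(=O)(=O)C(F)(F)F | intermediate
15 | 6-methoxy-2-methylnaphthalen-1-yl trifluoromethanesulfonate | COc1ccc2c(OS(=O)(=O)C(F)(F)F)c(C)ccc2c1 | intermediate
16 | 4-methylpent-1-en-3-ol (racemic) | C=CC(O)C(C)C | starting material
17 | 1-(6-methoxy-2-methylnaphthalen-1-yl)-4-methylpentan-3-one | COc1ccc2c(CCC(=O)C(C)C)c(C)ccc2c1 | intermediate
18 | 1-(5-bromo-6-methoxy-2-methylnaphthalen-1-yl)-4-methylpentan-3-one | COc1ccc2c(CCC(=O)C(C)C)c(C)ccc2c1Br | intermediate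
19 | 1-[6-methoxy-2-methyl-5-(propan-2-yl)naphthalen-1-yl]-4-methylpentan-3-one | COc1ccc2c(CCC(=O)C(C)C)c(C)ccc2c1C(C)C | intermediate
20 | 2-{2-[6-methoxy-2-methyl-5-(propan-2-yl)naphthalen-1-yl]ethyl}-2-(propan-2-yl)-1,3-dioxolane | COc1ccc2c(CCC3(C(C)C)OCCO3)c(C)ccc2c1C(C)C | intermediate
21 | {3-methoxy-7-methyl-4-(propan-2-yl)-8-[2-(2-(propan-2-yl)-1,3-dioxolan-2-yl)ethyl]naphthalen-2-yl}lithium (not isolated) | COc1c([Li])cc2c(CCC3(C(C)C)OCCO3)c(C)ccc2c1C(C)C | intermediate
22 | 2-{2-[7-bromo-6-methoxy-2-methyl-5-(propan-2-yl)naphthalen-1-yl]ethyl}-2-(propan-2-yl)-1,3-dioxolane | COc1c(Br)cc2c(CCC3(C(C)C)OCCO3)c(C)ccc2c1C(C)C | intermediate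
23 | 3β-acetoxy-12-methoxy-7α-{3-methoxy-7-methyl-4-(propan-2-yl)-8-[2-(2-(propan-2-yl)-1,3-dioxolan-2-yl)ethyl]naphthalen-2-yl}abieta-8,11,13-trien-6-one | Cc1ccc2c(C(C)C)c(OC)c(cc2c1CCC1(C(C)C)OCCO1)[C@H]1c2cc(C(C)C)c(OC)cc2[C@@]2(C)CC[C@H](OC(C)=O)C(C)(C)[C@@H]2C1=O | intermediate
24 | 3β-acetoxy-12-hydroxy-7α-[3-hydroxy-7-methyl-8-(4-methyl-3-oxopentyl)-4-(propan-2-yl)naphthalen-2-yl]abieta-8,11,13-trien-6-one (not isolated) | Cc1ccc2c(C(C)C)c(O)c(cc2c1CCC(=O)C(C)C)[C@H]1c2cc(C(C)C)c(O)cc2[C@@]2(C)CC[C@H](OC(C)=O)C(C)(C)[C@@H]2C1=O | intermediate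
25 | 3β-acetoxy-12-hydroxy-7-[7-methyl-8-(4-methyl-3-oxopentyl)-4-(propan-2-yl)naphthalen-2-yl]abieta-6,8,11,13-tetraene 6,3′-cyclic ether (aromatic naphtho[2,3-b]furan) | Cc1ccc2c(C(C)C)c3c(cc2c1CCC(=O)C(C)C)c1-c2cc(C(C)C)c(O)cc2[C@@]2(C)CC[C@H](OC(C)=O)C(C)(C)[C@@H]2c1o3 | intermediate
26 | 3β-acetoxy-12-hydroxy-7α-[7-methyl-8-(4-methyl-3-oxopentyl)-4-(propan-2-yl)naphthalen-2-yl]abieta-8,11,13-triene 6α,3′-cyclic ether (6β-H, 7β-H) | Cc1ccc2c(C(C)C)c3c(cc2c1CCC(=O)C(C)C)[C@H]1c2cc(C(C)C)c(O)cc2[C@@]2(C)CC[C@H](OC(C)=O)C(C)(C)[C@@H]2[C@H]1O3 | intermediate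
27 | CNP0584944.1: 3β,12-dihydroxy-7α-[7-methyl-8-(4-methyl-3-oxopentyl)-4-(propan-2-yl)naphthalen-2-yl]abieta-8,11,13-triene 6α,3′-cyclic ether | Cc1ccc2c(C(C)C)c3c(cc2c1CCC(=O)C(C)C)[C@H]1c2cc(C(C)C)c(O)cc2[C@@]2(C)CC[C@H](O)C(C)(C)[C@@H]2[C@H]1O3 | target

**Step count and risks**

Total step count: 19. Longest linear sequence: 12 steps (steps 8 to 19, from 12).

Steps most likely to fail:

Step 7. The C10 cation may be taken by chloride or lose a proton faster than the arene captures it, the olefin of 4 may isomerise before it is acylated, and the arene may enter C10 with poor discrimination between the two faces because the 1,4-induction from the acetate is weak. The fallback separates the two bond formations. It sets out from 9 and 4: acylation with SnCl4 in CH2Cl2 at −78 °C followed by Et3N should allow the enone 10 to be isolated (Kondakov acylation). A separate ring closure with CF3SO3H in CH2Cl2 at −40 °C (intramolecular Friedel–Crafts conjugate alkylation) then returns to the route at 11. In this form C5 is trigonal when ring B closes, the closure can be run under conditions chosen for facial control alone, and a C10 diastereomer is removed at 11. This fallback makes no compound outside the list (F0).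

Step 18. Protonation may occur at C7 in place of C6, followed by hydride delivery to the resulting oxocarbenium ion from the open α face; this would give the cis-fused ring with both new hydrogens α. The side-chain ketone may also be reduced. The fallback forms the C6–O bond by substitution with inversion. It sets out from 23, before the furan is made. Luche reduction (NaBH4, CeCl3·7H2O, MeOH/THF, 0 °C) should deliver hydride from the α face, away from the syn-axial methyl groups, and give the 6β-alcohol F1. NaSEt in DMF at 120 °C then cleaves both aryl methyl ethers and the acetate to give the tetrol F2. Mitsunobu cycloetherification (PPh3, diisopropyl azodicarboxylate, THF) lets the naphthol oxygen displace the activated 6β-oxygen with inversion to give the cis-fused ketal F3. 1 M HCl in THF then frees the side-chain ketone, and the route is rejoined at 27.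

Step 16. Carbon–carbon bond formation at the congested C7 may be slow, so that enolisation toward C5 (loss of the trans ring fusion) or self-condensation of the ketone takes over. The fallback reverses the polarity of the coupling. It sets out from 11 and from the aryllithium 21 of step 15. PhNMe3Br3 in THF at 0 °C brominates the benzylic α-carbon of 11 to give the 7α-bromo ketone F4. ZnCl2 converts 21 to the arylzinc chloride F5. A Negishi arylation of the α-bromo ketone with NiCl2·glyme and a 2,6-bis(oxazolinyl)pyridine ligand in THF at −30 °C joins F4 and F5 and returns to the route at 23.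

Further compounds
F0 | step 7 | none | none
F1 | step 18 | 3β-acetoxy-6β-hydroxy-12-methoxy-7α-{3-methoxy-7-methyl-4-(propan-2-yl)-8-[2-(2-(propan-2-yl)-1,3-dioxolan-2-yl)ethyl]naphthalen-2-yl}abieta-8,11,13-triene | Cc1ccc2c(C(C)C)c(OC)c(cc2c1CCC1(C(C)C)OCCO1)[C@H]1c2cc(C(C)C)c(OC)cc2[C@@]2(C)CC[C@H](OC(C)=O)C(C)(C)[C@@H]2[C@@H]1O
F2 | step 18 | 3β,6β,12-trihydroxy-7α-{3-hydroxy-7-methyl-4-(propan-2-yl)-8-[2-(2-(propan-2-yl)-1,3-dioxolan-2-yl)ethyl]naphthalen-2-yl}abieta-8,11,13-triene | Cc1ccc2c(C(C)C)c(O)c(cc2c1CCC1(C(C)C)OCCO1)[C@H]1c2cc(C(C)C)c(O)cc2[C@@]2(C)CC[C@H](O)C(C)(C)[C@@H]2[C@@H]1O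
F3 | step 18 | ethylene ketal (1,3-dioxolane) of 27 at the side-chain ketone | Cc1ccc2c(C(C)C)c3c(cc2c1CCC1(C(C)C)OCCO1)[C@H]1c2cc(C(C)C)c(O)cc2[C@@]2(C)CC[C@H](O)C(C)(C)[C@@H]2[C@H]1O3
F4 | step 16 | 3β-acetoxy-7α-bromo-12-methoxyabieta-8,11,13-trien-6-one | Br[C@H]1c2cc(C(C)C)c(OC)cc2[C@@]2(C)CC[C@H](OC(C)=O)C(C)(C)[C@@H]2C1=O
F5 | step 16 | {3-methoxy-7-methyl-4-(propan-2-yl)-8-[2-(2-(propan-2-yl)-1,3-dioxolan-2-yl)ethyl]naphthalen-2-yl}zinc chloride | COc1c([Zn]Cl)cc2c(CCC3(C(C)C)OCCO3)c(C)ccc2c1C(C)C
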